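The chemist who made the forecast and a colleague read the same two runs and disagree about why they stop.

| flask | starting material | partner | scavenger | remark | time |
|---|---|---|---|---|---|
| epsilon | 0.20 M | 1.1 equiv | 0.30 equiv | run made earlier |  |
| delta | 0.30 M | 1.1 equiv | 0.30 equiv | run made earlier |  |
| flask | 0.40 M | 1.10 equiv | 0.300 equiv |  | 20 h |

| run | time / h | starting material / % | mono adduct / % |
|---|---|---|---|
| epsilon | 1.50 | 50 | 16 |
| epsilon | 4.00 | 40 | 15 |
| epsilon | 8.00 | 36 | 11 |
| epsilon | 20.0 | 32 | 15 |
| delta | 5.00 | 38 | 16 |
| delta | 10.0 | 31 | 13 |
| delta | 15.0 | 31 | 15 |
| delta | 20.0 | 34 | 14 |

(standard deviation of a reading: 2 percentage points)

- part of the starting material that has reacted at 20 h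
- share of the unused partner that is free and not bound as idle adduct, at 20 h

- for released group the idle adduct is counted in
- what may be going on: scavenger + released group -> scavenged by-product; partner + mono adduct -> double product + released group; partner + released group <-> idle adduct; starting material + partner -> mono adduct + released group; partner + other mono adduct -> double product + released group; starting material + partner -> other mono adduct + released group
- the earlier runs do not show how much of partner is bound; that part of a forecast is a guess

Both runs end with about a third of the starting material left, at either concentration. The chemist who made the forecast sees poisoning: once the scavenger is used, “each further released group ties up one partner as idle adduct”. That chemist expects 68 % reacted, about 0.4 equiv of partner unused, and 3 % of it free.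

The colleague sees partner used up, as the limiting reagent: either mono adduct takes one partner and the double product takes two. If the charge of 1.1 equiv is gone when 67.0 % has reacted, a reading with the scatter of the runs, then she gets 1.64 equiv, the partner spend: partner used per starting material reacted. It lies between one and two, as her view requires. For this flask, if the spend holds at the higher concentration, the charge of 1.10 equiv divided by it gives 67.1 % reacted, and on her view the partner is then used up. She gives no figure for the free share, since the runs do not show how much partner is bound.

In the flask, 66.0 % has reacted and 51.9 % of the unused partner is free, but 0 % of the partner charge remains beside 2.89 × 10⁻⁷ M of idle adduct, so the flask's spend is 1.67 equiv.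

    scavenger + released group → scavenged by-product (k = 0.0430 /M/s)
    partner + mono adduct → double product + released group (k = 0.00300 /M/s)
    partner + released group ⇌ idle adduct, settled at all times (K = 2.90 /M)
    starting material + partner → mono adduct + released group (k = 9.70 × 10⁻⁴ /M/s)
    partner + other mono adduct → double product + released group (k = 1.10 × 10⁻⁴ /M/s)
    starting material + partner → other mono adduct + released group (k = 1.30 × 10⁻⁴ /M/s)

The constant for partner with mono adduct is 3.09 times that for the step making mono adduct. At 0.320 h, mono adduct was made just 1.27 times as fast as it was used up. The idle adduct of the forecast has its place early in this flask: at 2.00 h the flask held 0.0199 M of it beside 0.0271 M of free partner, and at 10.0 h less, 1.34 × 10⁻⁴ M.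

With 0.16 M of starting material and the same equivalents, the spend again gives 67.1 % reacted; that flask gives 66.0 %.

Readings and results were computed with made-up constants, and the scatter is random.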